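**Strategy.** The route rests on cutting the C3–C4 bond of the dihydropyran ring. C3 and C4 are its only adjacent unsubstituted methylenes: C4 hangs on aromatic C4a of ring A, C3 on the O1-bearing stereocentre C2. Both are therefore introduced as vinyl termini of a 2-vinylphenyl (S)-1-arylallyl ether, made by iridium-catalysed allylic etherification. Ring-closing metathesis joins them as C3=C4, and diimide reduction in the same flask gives the (2S)-flavan in one operation. C8 of this flavan is then coupled to an (E)-diarylacrylate; Sharpless epoxidation and a fluoride-triggered epoxide-opening/SNAr cascade build the spiro bis-benzofuran, and hydrogenolysis ends the route.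

Key step: step 6

Remark: locants C2–C8a follow chromane (flavan) numbering, primed locants the dihydrofuran ring, doubly primed locants the benzofuranone; Bn = benzyl, Ar = 4-(benzyloxy)phenyl, SEM = 2-(trimethylsilyl)ethoxymethyl, FL = (2S)-5-(benzyloxy)-2-Ar-7-(SEM-oxy)chroman-8-yl, L* = (Sa,Sc,Sc)-(1,1′-binaphthalene-2,2′-diyl) N,N-bis(1-phenylethyl)phosphoramidite; the six starting materials (1, 2, 4, 12, 13, 22) are assumed to be purchasable.

Step 1
Reactants: 1 4-(benzyloxy)styrene; 2 allyl methyl carbonate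
Product: 3 (E)-3-Ar-prop-2-en-1-yl methyl carbonate
Conditions: 2 (3 equiv), second-generation Hoveyda–Grubbs catalyst (2 mol %), CH2Cl2, 40 °C
Reagents that add atoms: none
Why: Olefin cross-metathesis of a styrene with an excess of the allyl carbonate should give the aryl-conjugated E-alkene, the thermodynamic isomer, with loss of ethene.

Step 2
Reactants: 4 2,4,6-trihydroxybenzaldehyde
Product: 5 2,6-dihydroxy-4-(SEM-oxy)benzaldehyde
Conditions: SEMCl (1.05 equiv), iPr2NEt, CH2Cl2, 0 °C
Reagents that add atoms: 2-(trimethylsilyl)ethoxymethyl chloride, ClCOCC[Si](C)(C)C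
Why: Williamson-type O-alkylation should occur at the 4-hydroxyl, the most acidic one and the only one not tied up in a hydrogen bond to the formyl group.

Step 3
Reactants: 5 2,6-dihydroxy-4-(SEM-oxy)benzaldehyde
Product: 6 2-(benzyloxy)-6-hydroxy-4-(SEM-oxy)benzaldehyde
Conditions: BnBr (1.05 equiv), K2CO3, DMF, 23 °C
Reagents that add atoms: benzyl bromide, BrCc1ccccc1
Why: Williamson benzylation of one of the two equivalent chelated hydroxyls should stop at the mono-ether because the remaining hydroxyl is then fully engaged in the hydrogen bond to the aldehyde.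

Step 4
Reactants: 6 2-(benzyloxy)-6-hydroxy-4-(SEM-oxy)benzaldehyde
Product: 7 3-(benzyloxy)-2-ethenyl-5-(SEM-oxy)phenol
Conditions: Ph3PCH3Br (3 equiv), KOtBu (3 equiv), THF, 0 → 23 °C
Reagents that add atoms: methyltriphenylphosphonium bromide, C[P+](c1ccccc1)(c1ccccc1)c1ccccc1.[Br-]
Why: Wittig methylenation with excess ylide (one equivalent is held by the phenoxide) should convert the formyl group into the vinyl group whose inner carbon is the future C4.

Step 5
Reactants: 7 3-(benzyloxy)-2-ethenyl-5-(SEM-oxy)phenol; 3 (E)-3-Ar-prop-2-en-1-yl methyl carbonate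
Product: 8 1-(benzyloxy)-3-{[(1S)-1-Ar-prop-2-en-1-yl]oxy}-2-ethenyl-5-(SEM-oxy)benzene
Conditions: [Ir(cod)Cl]2 (2 mol %), L* (4 mol %), n-PrNH2 (pre-activation), K3PO4, THF, 23 °C
Reagents that add atoms: none
Why: Iridium-catalysed asymmetric allylic etherification should deliver the phenoxide to the aryl-substituted terminus of the allyliridium intermediate (branched ether), and the (Sa,Sc,Sc) ligand is the enantiomer expected, from the facial preference of this catalyst class with aryl allyl carbonates and heteroatom nucleophiles, to set the (S) configuration of the future C2.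

Step 6
Reactants: 8 (S)-1-arylallyl 2-vinylphenyl ether
Product: 10 (2S)-5-(benzyloxy)-2-Ar-7-(SEM-oxy)chromane (FL–H), via 2H-chromene 9 (not isolated)
Conditions: second-generation Grubbs catalyst (5 mol %), CH2Cl2 (0.01 M), 40 °C; ethyl vinyl ether; then 2-nitrobenzenesulfonohydrazide, Et3N, 23 °C
Reagents that add atoms: none
Why: The ruthenium alkylidene is loaded onto the less hindered allyl-ether alkene and, by [2+2] cycloaddition with the ortho vinyl group and cycloreversion through a ruthenacyclobutane, expels ethene and joins C3 to C4 as the cis C3=C4 bond of 2H-chromene 9; diimide generated in the same flask then transfers two hydrogens suprafacially through a six-membered cyclic transition state to give the C3H2–C4H2 unit. The closest known reaction type is ring-closing olefin metathesis of 2-vinylphenyl 1-arylallyl ethers to 2-aryl-2H-chromenes, followed by metal-free diimide saturation of a cis-disubstituted alkene. The one ring closed is the six-membered dihydropyran, formed by intramolecular alkene–alkene metathesis of two monosubstituted alkenes, the endocyclic alkene being necessarily cis. No new stereocentre arises, and C2 from step 5 is neither ionised nor deprotonated in either event. The step needs ring closure to outrun intermolecular metathesis, which the ortho disposition of the two alkenes and dilution secure; it also needs saturation without migration of the double bond into conjugation with O1 (which would erase C2) and without hydrogenolysis of benzyl ethers or of the C2–O1 bond, which is why the catalyst is quenched and diimide is used in place of a metal hydride or heterogeneous hydrogenation.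

Step 7
Reactants: 10 flavan FL–H
Product: 11 (2S)-5-(benzyloxy)-8-bromo-2-Ar-7-(SEM-oxy)chromane (FL–Br)
Conditions: NBS (1.0 equiv), CH2Cl2, −78 → −20 °C, dark
Reagents that add atoms: N-bromosuccinimide, O=C1CCC(=O)N1Br
Why: Electrophilic aromatic bromination of the phloroglucinol-type ring A should occur at C8, flanked by the ring oxygen O1 and the SEM ether, rather than at C6, which is shielded by two freely rotating alkoxy groups, as is usual for 5,7-dialkoxyflavans.

Step 8
Reactants: 12 4-(benzyloxy)benzaldehyde; 13 ethyl (triphenylphosphoranylidene)acetate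
Product: 15 ethyl (2Z)-2-bromo-3-Ar-prop-2-enoate, via bromo ylide 14 (not isolated)
Conditions: 13, NBS, CH2Cl2, −20 °C; then 12, 23 °C
Reagents that add atoms: N-bromosuccinimide, O=C1CCC(=O)N1Br
Why: α-Bromination of the stabilised ylide gives the bromo ylide, whose Wittig olefination should place the ester trans to the aryl group and so give the (Z)-bromoalkene with bromine cis to Ar.

Step 9
Reactants: 11 bromoflavan FL–Br; 15 ethyl (2Z)-2-bromo-3-Ar-prop-2-enoate
Product: 18 ethyl (2E)-3-Ar-2-FL-prop-2-enoate, via aryllithium 16 (not isolated), via arylzinc chloride 17 (not isolated)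
Conditions: t-BuLi (2.1 equiv), THF, −78 °C; ZnCl2, −78 → 23 °C; then 15, Pd2(dba)3 (2.5 mol %), SPhos (10 mol %), THF, 50 °C
Reagents that add atoms: none
Why: Bromine–lithium exchange, transmetalation to zinc and Negishi coupling with retention of alkene geometry should replace the vinylic bromine by ring A, so that the two aryl groups end up cis and the ester trans to Ar.

Step 10
Reactants: 18 ethyl (2E)-3-Ar-2-FL-prop-2-enoate
Product: 19 (2E)-3-Ar-2-FL-prop-2-en-1-ol
Conditions: DIBAL-H (2.5 equiv), CH2Cl2, −78 → 0 °C; Rochelle salt work-up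
Reagents that add atoms: none
Why: 1,2-Reduction of the conjugated ester by the aluminium hydride should give the allylic alcohol without change of alkene geometry.

Step 11
Reactants: 19 (2E)-3-Ar-2-FL-prop-2-en-1-ol
Product: 20 [(2R,3R)-3-Ar-2-FL-oxiran-2-yl]methanol
Conditions: Ti(OiPr)4 (10 mol %), D-(−)-diethyl tartrate (13 mol %), t-BuOOH (2 equiv), 4 Å MS, CH2Cl2, −25 °C
Reagents that add atoms: tert-butyl hydroperoxide, CC(C)(C)OO
Why: Sharpless asymmetric epoxidation with the D-(−)-tartrate should give the (2R,3R)-epoxide, the mirror image of the (2S,3S) sense that L-(+)-tartrate imposes on (E)-2,3-diarylallyl alcohols, under reagent control that overrides the remote C2 centre; this fixes the oxygen-bearing quaternary carbon (future spiro centre) and the benzylic carbon that is inverted in step 17.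

Step 12
Reactants: 20 [(2R,3R)-3-Ar-2-FL-oxiran-2-yl]methanol
Product: 21 (2S,3R)-3-Ar-2-FL-oxirane-2-carbaldehyde
Conditions: Dess–Martin periodinane, pyridine, CH2Cl2, 0 °C
Reagents that add atoms: none
Why: Buffered Dess–Martin oxidation should give the non-enolisable epoxy aldehyde without opening the acid-labile epoxide (the change of descriptor at C2 is only a change of CIP ranking).

Step 13
Reactants: 22 5-fluorobenzene-1,3-diol
Product: 23 1,3-bis(benzyloxy)-5-fluorobenzene
Conditions: BnBr (2.2 equiv), K2CO3, DMF, 60 °C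
Reagents that add atoms: benzyl bromide, BrCc1ccccc1
Why: Double Williamson etherification of the resorcinol.

Step 14
Reactants: 23 1,3-bis(benzyloxy)-5-fluorobenzene
Product: 24 1,5-bis(benzyloxy)-2-bromo-3-fluorobenzene
Conditions: NBS (1.0 equiv), MeCN, 0 → 23 °C
Reagents that add atoms: N-bromosuccinimide, O=C1CCC(=O)N1Br
Why: Electrophilic bromination should go para to one benzyloxy group and ortho to the other, at the site next to fluorine, in preference to the more hindered site between the two benzyloxy groups.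

Step 15
Reactants: 24 1,5-bis(benzyloxy)-2-bromo-3-fluorobenzene; 21 (2S,3R)-3-Ar-2-FL-oxirane-2-carbaldehyde
Product: 26 [2,4-bis(benzyloxy)-6-fluorophenyl][(2R,3R)-3-Ar-2-FL-oxiran-2-yl]methanol, via aryllithium 25 (not isolated)
Conditions: 24, n-BuLi (1.05 equiv), THF, −78 °C; then 21, −78 °C; H2O
Reagents that add atoms: none
Why: Bromine–lithium exchange at −78 °C (below the temperature at which the ortho-fluoro aryllithium loses LiF) and 1,2-addition to the aldehyde should give the carbinol as a mixture of epimers at the new centre, which is removed in step 16.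

Step 16
Reactants: 26 epoxy carbinol
Product: 27 [2,4-bis(benzyloxy)-6-fluorophenyl][(2S,3R)-3-Ar-2-FL-oxiran-2-yl]methanone
Conditions: Dess–Martin periodinane, pyridine, CH2Cl2, 23 °C
Reagents that add atoms: none
Why: Dess–Martin oxidation should convert both carbinol epimers into the single epoxy ketone, which has no enolisable hydrogen.

Step 17
Reactants: 27 epoxy ketone
Product: 30 penta-O-benzyl-daphnodorin C, via phenoxide 28 (not isolated), via hydroxy ketone 29 (not isolated)
Conditions: TBAF (4 equiv), 4 Å MS, THF–DMPU, 23 → 60 °C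
Reagents that add atoms: none
Why: Fluoride-induced SEM cleavage unveils the C7 phenoxide, which should open the epoxide at the benzylic carbon in a 5-endo SN2 manner with inversion (C2′ becomes S, Ar cis to the tertiary oxygen), and the tertiary alkoxide thus released should close the benzofuranone by intramolecular SNAr on the ortho-fluoro ketone with retention at the quaternary carbon (spiro centre S).

Step 18
Reactants: 30 penta-O-benzyl-daphnodorin C
Product: 31 daphnodorin C
Conditions: H2 (1 atm), 10% Pd/C, EtOAc–MeOH, 23 °C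
Reagents that add atoms: none
Why: Hydrogenolysis of the five benzyl ethers under neutral conditions should free all phenols without the base that could open the spiro ether through a quinone methide once the C5 hydroxyl is free.

**Compound list**

1 | 4-(benzyloxy)styrene | C=Cc1ccc(OCc2ccccc2)cc1 | starting material
2 | allyl methyl carbonate | C=CCOC(=O)OC | starting material
3 | (E)-3-[4-(benzyloxy)phenyl]prop-2-en-1-yl methyl carbonate | COC(=O)OC/C=C/c1ccc(OCc2ccccc2)cc1 | intermediate
4 | 2,4,6-trihydroxybenzaldehyde | O=Cc1c(O)cc(O)cc1O | starting material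
5 | 2,6-dihydroxy-4-{[2-(trimethylsilyl)ethoxy]methoxy}benzaldehyde | O=Cc1c(O)cc(OCOCC[Si](C)(C)C)cc1O | intermediate
6 | 2-(benzyloxy)-6-hydroxy-4-{[2-(trimethylsilyl)ethoxy]methoxy}benzaldehyde | O=Cc1c(O)cc(OCOCC[Si](C)(C)C)cc1OCc1ccccc1 | intermediate
7 | 3-(benzyloxy)-2-ethenyl-5-{[2-(trimethylsilyl)ethoxy]methoxy}phenol | C=Cc1c(O)cc(OCOCC[Si](C)(C)C)cc1OCc1ccccc1 | intermediate
8 | 1-(benzyloxy)-3-{[(1S)-1-[4-(benzyloxy)phenyl]prop-2-en-1-yl]oxy}-2-ethenyl-5-{[2-(trimethylsilyl)ethoxy]methoxy}benzene | C=C[C@H](Oc1cc(OCOCC[Si](C)(C)C)cc(OCc2ccccc2)c1C=C)c1ccc(OCc2ccccc2)cc1 | intermediate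
9 | (2S)-5-(benzyloxy)-2-[4-(benzyloxy)phenyl]-7-{[2-(trimethylsilyl)ethoxy]methoxy}-2H-chromene | O1[C@H](c2ccc(OCc3ccccc3)cc2)C=Cc2c(OCc3ccccc3)cc(OCOCC[Si](C)(C)C)cc21 | intermediate (not isolated)
10 | (2S)-5-(benzyloxy)-2-[4-(benzyloxy)phenyl]-7-{[2-(trimethylsilyl)ethoxy]methoxy}chromane (FL–H) | O1[C@H](c2ccc(OCc3ccccc3)cc2)CCc2c(OCc3ccccc3)cc(OCOCC[Si](C)(C)C)cc21 | intermediate
11 | (2S)-5-(benzyloxy)-2-[4-(benzyloxy)phenyl]-8-bromo-7-{[2-(trimethylsilyl)ethoxy]methoxy}chromane (FL–Br) | O1[C@H](c2ccc(OCc3ccccc3)cc2)CCc2c(OCc3ccccc3)cc(OCOCC[Si](C)(C)C)c(Br)c21 | intermediate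
12 | 4-(benzyloxy)benzaldehyde | O=Cc1ccc(OCc2ccccc2)cc1 | starting material
13 | ethyl (triphenylphosphoranylidene)acetate | CCOC(=O)C=P(c1ccccc1)(c1ccccc1)c1ccccc1 | starting material
14 | ethyl bromo(triphenylphosphoranylidene)acetate | CCOC(=O)C(Br)=P(c1ccccc1)(c1ccccc1)c1ccccc1 | intermediate (not isolated)
15 | ethyl (2Z)-3-[4-(benzyloxy)phenyl]-2-bromoprop-2-enoate | CCOC(=O)/C(Br)=C/c1ccc(OCc2ccccc2)cc1 | intermediate
16 | FL–Li, the 8-lithio derivative of 10 | [Li]c1c(OCOCC[Si](C)(C)C)cc(OCc2ccccc2)c2c1O[C@H](c1ccc(OCc3ccccc3)cc1)CC2 | intermediate (not isolated)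
17 | FL–ZnCl, the 8-(chlorozincio) derivative of 10 | Cl[Zn]c1c(OCOCC[Si](C)(C)C)cc(OCc2ccccc2)c2c1O[C@H](c1ccc(OCc3ccccc3)cc1)CC2 | intermediate (not isolated)
18 | ethyl (2E)-3-[4-(benzyloxy)phenyl]-2-FL-prop-2-enoate (aryl groups cis) | CCOC(=O)/C(=C/c1ccc(OCc2ccccc2)cc1)c1c(OCOCC[Si](C)(C)C)cc(OCc2ccccc2)c2c1O[C@H](c1ccc(OCc3ccccc3)cc1)CC2 | intermediate
19 | (2E)-3-[4-(benzyloxy)phenyl]-2-FL-prop-2-en-1-ol | OC/C(=C/c1ccc(OCc2ccccc2)cc1)c1c(OCOCC[Si](C)(C)C)cc(OCc2ccccc2)c2c1O[C@H](c1ccc(OCc3ccccc3)cc1)CC2 | intermediate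
20 | [(2R,3R)-3-[4-(benzyloxy)phenyl]-2-FL-oxiran-2-yl]methanol | OC[C@@]1(c2c(OCOCC[Si](C)(C)C)cc(OCc3ccccc3)c3c2O[C@H](c2ccc(OCc4ccccc4)cc2)CC3)O[C@@H]1c1ccc(OCc2ccccc2)cc1 | intermediate
21 | (2S,3R)-3-[4-(benzyloxy)phenyl]-2-FL-oxirane-2-carbaldehyde | O=C[C@@]1(c2c(OCOCC[Si](C)(C)C)cc(OCc3ccccc3)c3c2O[C@H](c2ccc(OCc4ccccc4)cc2)CC3)O[C@@H]1c1ccc(OCc2ccccc2)cc1 | intermediate
22 | 5-fluorobenzene-1,3-diol | Oc1cc(O)cc(F)c1 | starting material
23 | 1,3-bis(benzyloxy)-5-fluorobenzene | Fc1cc(OCc2ccccc2)cc(OCc2ccccc2)c1 | intermediate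
24 | 1,5-bis(benzyloxy)-2-bromo-3-fluorobenzene | Fc1cc(OCc2ccccc2)cc(OCc2ccccc2)c1Br | intermediate
25 | [2,4-bis(benzyloxy)-6-fluorophenyl]lithium | [Li]c1c(F)cc(OCc2ccccc2)cc1OCc1ccccc1 | intermediate (not isolated)
26 | [2,4-bis(benzyloxy)-6-fluorophenyl][(2R,3R)-3-[4-(benzyloxy)phenyl]-2-FL-oxiran-2-yl]methanol (both carbinol epimers) | OC(c1c(F)cc(OCc2ccccc2)cc1OCc1ccccc1)[C@@]1(c2c(OCOCC[Si](C)(C)C)cc(OCc3ccccc3)c3c2O[C@H](c2ccc(OCc4ccccc4)cc2)CC3)O[C@@H]1c1ccc(OCc2ccccc2)cc1 | intermediate
27 | [2,4-bis(benzyloxy)-6-fluorophenyl][(2S,3R)-3-[4-(benzyloxy)phenyl]-2-FL-oxiran-2-yl]methanone | O=C(c1c(F)cc(OCc2ccccc2)cc1OCc1ccccc1)[C@@]1(c2c(OCOCC[Si](C)(C)C)cc(OCc3ccccc3)c3c2O[C@H](c2ccc(OCc4ccccc4)cc2)CC3)O[C@@H]1c1ccc(OCc2ccccc2)cc1 | intermediate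
28 | 7-hydroxy analogue of 27 (SEM removed), present as its tetrabutylammonium phenoxide | O=C(c1c(F)cc(OCc2ccccc2)cc1OCc1ccccc1)[C@@]1(c2c(O)cc(OCc3ccccc3)c3c2O[C@H](c2ccc(OCc4ccccc4)cc2)CC3)O[C@@H]1c1ccc(OCc2ccccc2)cc1 | intermediate (not isolated)
29 | hydroxy ketone: (2S)-5-(benzyloxy)-2-Ar-chromane fused at O7–C8 with a 2,3-dihydrofuran ring; C2′ (S) bears H and Ar, C3′ (S) bears OH and the 2,4-bis(benzyloxy)-6-fluorobenzoyl group, Ar cis to OH; present as its alkoxide | O=C(c1c(F)cc(OCc2ccccc2)cc1OCc1ccccc1)[C@]1(O)c2c(cc(OCc3ccccc3)c3c2O[C@H](c2ccc(OCc4ccccc4)cc2)CC3)O[C@H]1c1ccc(OCc2ccccc2)cc1 | intermediate (not isolated)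
30 | penta-O-benzyl-daphnodorin C (2S,2′S,3′S; C3′ is spiro C2″ of 4,6-bis(benzyloxy)benzofuran-3(2H)-one; Ar at C2′ cis to the benzofuranone ring oxygen) | O=C1c2c(OCc3ccccc3)cc(OCc3ccccc3)cc2O[C@]12c1c(cc(OCc3ccccc3)c3c1O[C@H](c1ccc(OCc4ccccc4)cc1)CC3)O[C@H]2c1ccc(OCc2ccccc2)cc1 | intermediate
31 | daphnodorin C (2S,2′S,3′S) | O=C1c2c(O)cc(O)cc2O[C@]12c1c(cc(O)c3c1O[C@H](c1ccc(O)cc1)CC3)O[C@H]2c1ccc(O)cc1 | target

**Step count.** 18 steps in total. The longest linear sequence is 14 steps (steps 2–7, 9–12 and 15–18, from 2,4,6-trihydroxybenzaldehyde).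

**Steps most likely to fail, with fallbacks**

Step 17. The liberated phenoxide may attack the fluoroarene (seven-membered SNAr) or the epoxy ketone may degrade under basic fluoride before the epoxide opens. The fallback unveils the phenoxide before the fluoroarene is present; it sets out from 20 and returns at 30. Epoxy alcohol 20 is treated with TBAF (THF–DMPU, 50 °C); SEM cleavage and 5-endo opening with inversion should give the dihydrofuran diol F1. Parikh–Doering oxidation (SO3·pyridine, DMSO, iPr2NEt, chosen because it does not cleave glycols) should give the hydroxy aldehyde F2. Aryllithium 25 (2.2 equiv, −78 °C) should add to give the carbinol diol F3. A second Parikh–Doering oxidation should give hydroxy ketone 29, now isolated, and NaH in THF should close the benzofuranone by SNAr to 30.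

Step 11. The titanium Lewis acid may open the very electron-rich diaryl epoxide as it forms, or turnover may stall at the hindered 2-aryl allylic alcohol. The fallback sets out from 19 and returns at 20 and makes no new compound (F0). It replaces the metal-tartrate system by base-buffered dioxirane epoxidation: D-fructose-derived ketone catalyst (1,2:4,5-di-O-isopropylidene-β-D-erythro-2,3-hexodiulo-2,6-pyranose), Oxone, K2CO3, Bu4NHSO4, MeCN–dimethoxymethane–aqueous buffer (pH 10.5), 0 °C. By the spiro transition-state model this ketone enantiomer is expected to attack the same alkene face as the D-(−)-tartrate system.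

Step 9. Transmetalation and reductive elimination at the doubly ortho-substituted arylzinc may be slow, leaving protodemetalation or E/Z scrambling of the alkenylpalladium intermediate to compete. The fallback sets out from 11 (through aryllithium 16) and returns at 19, bypassing 18 and step 10. Aryllithium 16 is converted with MgBr2·OEt2 into the aryl Grignard reagent F5. 3-[4-(Benzyloxy)phenyl]prop-2-yn-1-ol F4 is made by Sonogashira coupling of 1-(benzyloxy)-4-iodobenzene with prop-2-yn-1-ol (Pd(PPh3)2Cl2, CuI, Et3N) and is first deprotonated with MeMgBr. F5 is then added across its triple bond in an alkoxide-directed anti-carbomagnesiation (CuI cat., toluene, 80 °C). The aryl group goes to C2 and magnesium to C3 within a five-membered oxamagnesacycle, so protonolysis should give (E)-allylic alcohol 19 with the two aryl groups cis.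

Further compounds
F1 | step 17 | dihydrofuran diol: ring system of 29 with CH2OH in place of the aroyl group at C3′ (Ar at C2′ cis to the tertiary OH) | OC[C@]1(O)c2c(cc(OCc3ccccc3)c3c2O[C@H](c2ccc(OCc4ccccc4)cc2)CC3)O[C@H]1c1ccc(OCc2ccccc2)cc1
F2 | step 17 | hydroxy aldehyde: ring system of 29 with CHO in place of the aroyl group at C3′ | O=C[C@]1(O)c2c(cc(OCc3ccccc3)c3c2O[C@H](c2ccc(OCc4ccccc4)cc2)CC3)O[C@H]1c1ccc(OCc2ccccc2)cc1
F3 | step 17 | carbinol diol: 29 with the ketone reduced to CH(OH) (both carbinol epimers) | OC(c1c(F)cc(OCc2ccccc2)cc1OCc1ccccc1)[C@]1(O)c2c(cc(OCc3ccccc3)c3c2O[C@H](c2ccc(OCc4ccccc4)cc2)CC3)O[C@H]1c1ccc(OCc2ccccc2)cc1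
F0 | step 11 | none | none
F4 | step 9 | 3-[4-(benzyloxy)phenyl]prop-2-yn-1-ol | OCC#Cc1ccc(OCc2ccccc2)cc1
F5 | step 9 | FL–MgBr, the 8-(bromomagnesio) derivative of 10 | Br[Mg]c1c(OCOCC[Si](C)(C)C)cc(OCc2ccccc2)c2c1O[C@H](c1ccc(OCc3ccccc3)cc1)CC2
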